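**Retrosynthetic overview**

1. The target is the arecatannin tetramer epicatechin-(4β→8)-epicatechin-(4β→8)-epicatechin-(4β→8)-catechin. The last disconnections are global debenzylation and the central bond (C4 of unit 2 to C8 of unit 3), made by Lewis-acid coupling of two nine-fold benzylated dimers.
2. Both dimers come from one protected dimer, benzylated epicatechin-(4β→8)-catechin. As such it is units 3 and 4 (nucleophile); after inversion at C3 and activation at C4 of its lower unit it is units 1 and 2 (electrophile).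
3. Only the upper unit of this dimer comes from (−)-epicatechin. The lower flavan is built on a phloroglucinol ring A that already carries the upper unit at C8, and its pyran ring C is closed at C2–C3.
4. Enabling feature: in ring C, C2 bears only O1 (the ring A phenol oxygen), the catechol ring B and C3, so O1–C2(ring B) is an aryl 3,4-dioxygenated benzoate in disguise; C3–C4 sits on C4a ortho to O1, where a Claisen rearrangement from that same oxygen places an allyl group. Tebbe methylenation/ring-closing metathesis of this olefinic aryl ester gives the flav-2-ene, and C2=C3 then takes up both stereocentres by asymmetric hydroboration.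
5. Ring order: rings A, B and C of the upper unit are native; ring A of the new unit comes from 3,5-bis(benzyloxy)phenol, ring B from the benzoate, and ring C is formed last (step 9).

Key step: step 9

Assumption: 3,5-bis(benzyloxy)phenol and 3,4-bis(benzyloxy)benzoic acid are bought; units are counted 1 to 4 from the upper epicatechin to the terminal catechin, with flavan numbering (O1, C2, C3, C4, C4a, C5 to C8, C8a) in each unit.

**Route**

Step 1
Reactants: 1 (−)-epicatechin
Product: 2 5,7,3',4'-tetra-O-benzyl-(−)-epicatechin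
Conditions: BnBr, K2CO3, DMF, 0 °C → rt
Reagents that add atoms: benzyl bromide, BrCc1ccccc1
Why: Williamson etherification; carbonate deprotonates only the four phenols, so the secondary 3-OH stays free and no stereocentre is touched.

Step 2
Reactants: 2 5,7,3',4'-tetra-O-benzyl-(−)-epicatechin
Product: 3 3,5,7,3',4'-penta-O-benzyl-(−)-epicatechin
Conditions: NaH, BnBr, DMF, 0 °C → rt
Reagents that add atoms: benzyl bromide, BrCc1ccccc1
Why: Williamson etherification of the secondary alkoxide masks the 3-OH of the native unit against the Tebbe reagent, the borane and the oxidant used later, and the group leaves in the final hydrogenolysis.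

Step 3
Reactants: 3 3,5,7,3',4'-penta-O-benzyl-(−)-epicatechin
Product: 4 3,5,7,3',4'-penta-O-benzyl-4β-(2-ethoxyethoxy)epicatechin
Conditions: DDQ, 2-ethoxyethanol, CH2Cl2, rt
Reagents that add atoms: 2-ethoxyethanol, CCOCCO
Why: DDQ benzylic oxidation; hydride abstraction at C4 gives the ring-A-stabilised cation, which the alcohol should trap anti to the axial 3-OBn group (3,4-trans, 4β), and this centre is re-ionised in step 6.

Step 4
Reactants: 5 3,5-bis(benzyloxy)phenol
Product: 6 allyl 3,5-bis(benzyloxy)phenyl ether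
Conditions: allyl bromide, K2CO3, acetone, reflux
Reagents that add atoms: allyl bromide, C=CCBr
Why: Williamson etherification of the single phenol.

Step 5
Reactants: 6 allyl 3,5-bis(benzyloxy)phenyl ether
Product: 7 2-allyl-3,5-bis(benzyloxy)phenol
Conditions: PhNEt2, 190 °C
Reagents that add atoms: none
Why: aromatic Claisen rearrangement ([3,3]); the two ortho positions are equivalent, so one product should form, with the future C4–C3 unit next to the future O1.

Step 6
Reactants: 4 3,5,7,3',4'-penta-O-benzyl-4β-(2-ethoxyethoxy)epicatechin; 7 2-allyl-3,5-bis(benzyloxy)phenol (3 equiv)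
Product: 8 4β-[3-allyl-4,6-bis(benzyloxy)-2-hydroxyphenyl]-3,5,7,3',4'-penta-O-benzylepicatechin
Conditions: TMSOTf (cat.), CH2Cl2, −78 → −30 °C; aq. NaHCO3
Reagents that add atoms: none
Why: Lewis-acid Friedel–Crafts alkylation by the flavan C4 cation; attack anti to the axial 3-OBn group should set C4 as 4β (3,4-trans), at the arene position between OH and OBn (the analogue of flavan C8) in preference to the more hindered one between two OBn groups, and any regioisomer is removed here.

Step 7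
Reactants: 9 3,4-bis(benzyloxy)benzoic acid
Product: 10 3,4-bis(benzyloxy)benzoyl chloride
Conditions: (COCl)2, DMF (cat.), CH2Cl2, 0 °C → rt
Reagents that add atoms: oxalyl chloride, O=C(Cl)C(Cl)=O
Why: acid chloride formation through the Vilsmeier-type chloroiminium catalyst; benzyl ethers are inert.

Step 8
Reactants: 8 4β-[3-allyl-4,6-bis(benzyloxy)-2-hydroxyphenyl]-3,5,7,3',4'-penta-O-benzylepicatechin; 10 3,4-bis(benzyloxy)benzoyl chloride
Product: 11 6-allyl-3,5-bis(benzyloxy)-2-(3,5,7,3',4'-penta-O-benzylepicatechin-4β-yl)phenyl 3,4-bis(benzyloxy)benzoate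
Conditions: NaH, THF, 0 °C; then 10, 0 °C → rt
Reagents that add atoms: none
Why: O-acylation of the hindered sodium phenoxide by the aroyl chloride; the ester carbonyl carbon is the future C2 and the only carbonyl in the molecule.

Step 9
Reactants: 11 6-allyl-3,5-bis(benzyloxy)-2-(3,5,7,3',4'-penta-O-benzylepicatechin-4β-yl)phenyl 3,4-bis(benzyloxy)benzoate
Product: 13 3,5,7,3',4'-penta-O-benzylepicatechin-(4β→8)-5,7,3',4'-tetra-O-benzylflav-2-ene, via enol ether diene 12 (not isolated)
Conditions: Tebbe reagent Cp2Ti(μ-CH2)(μ-Cl)AlMe2 (4 equiv), THF, 0 → 25 °C, then 65 °C; 0.1 M NaOH quench, basic alumina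
Reagents that add atoms: none
Why: The Tebbe reagent releases Cp2Ti=CH2, which methylenates the aryl ester carbonyl through an oxatitanacyclobutane to the 1-aryl-1-aryloxyethene 12; on heating, further Cp2Ti=CH2 engages the terminal allyl alkene, and the resulting titanium alkylidene closes onto the enol ether through a titanacyclobutane, expelling ethylene and forming C2=C3. The closest known reaction type is the one-pot Tebbe methylenation/ring-closing metathesis of olefinic esters to six- and seven-membered cyclic enol ethers, together with Tebbe methylenation of phenyl benzoate to 1-phenoxy-1-phenylethene. The one ring closed is pyran ring C of the new flavan (O1, C2, C3, C4, C4a, C8a), by ring-closing olefin metathesis between the enol ether carbon C2 and the internal allyl carbon C3. No stereocentre is created: C2 and C3 leave the step as a trisubstituted enol ether and are set in steps 10 to 12, while the three stereocentres of the native unit are untouched because the reagent is non-acidic and the substrate has no free OH. The step needs ester-over-ether and terminal-alkene-over-product selectivity; the substrate has one carbonyl and one alkene, only the six-membered ring is geometrically possible, and the trisubstituted product enol ether is too hindered to re-enter metathesis. In the dimer later activated as the electrophile this bond is C2–C3 of unit 2; in the dimer used as the nucleophile it is C2–C3 of unit 4.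

Step 10
Reactants: 13 3,5,7,3',4'-penta-O-benzylepicatechin-(4β→8)-5,7,3',4'-tetra-O-benzylflav-2-ene
Product: 15 3,5,7,3',4'-penta-O-benzylepicatechin-(4β→8)-5,7,3',4'-tetra-O-benzylcatechin, via C3 alkylborane 14 (not isolated)
Conditions: IpcBH2 [from (+)-α-pinene], THF, −25 °C; then NaOH, H2O2, 0 °C → rt
Reagents that add atoms: hydrogen peroxide, OO
Why: Brown asymmetric hydroboration–oxidation; syn addition of H–B across C2=C3 with boron at C3 (β to O1, away from the aryl group), on the face chosen by the isopinocampheyl group in the sense known for 1-arylcycloalkenes, then oxidation with retention, should give the 2,3-trans (2R,3S) catechin-type unit.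

Step 11
Reactants: 15 3,5,7,3',4'-penta-O-benzylepicatechin-(4β→8)-5,7,3',4'-tetra-O-benzylcatechin
Product: 16 3,5,7,3',4'-penta-O-benzylepicatechin-(4β→8)-(2R)-5,7,3',4'-tetra-O-benzylflavan-3-one
Conditions: Dess–Martin periodinane, CH2Cl2, rt
Reagents that add atoms: none
Why: Dess–Martin oxidation of the only free alcohol under near-neutral conditions should leave the C2 stereocentre alpha to the new ketone intact, as in the oxidation of benzylated catechin to its flavan-3-one.

Step 12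
Reactants: 16 3,5,7,3',4'-penta-O-benzylepicatechin-(4β→8)-(2R)-5,7,3',4'-tetra-O-benzylflavan-3-one
Product: 17 3,5,7,3',4'-penta-O-benzylepicatechin-(4β→8)-5,7,3',4'-tetra-O-benzylepicatechin
Conditions: LiBH(s-Bu)3 (L-Selectride), LiBr, THF, −78 °C; then H2O
Reagents that add atoms: none
Why: hindered-hydride ketone reduction; the bulky borohydride should attack anti to the equatorial C2 aryl group and leave the axial 3-OH cis to it (2R,3R), as in the known catechin-to-epicatechin inversion.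

Step 13
Reactants: 17 3,5,7,3',4'-penta-O-benzylepicatechin-(4β→8)-5,7,3',4'-tetra-O-benzylepicatechin
Product: 18 3,5,7,3',4'-penta-O-benzylepicatechin-(4β→8)-5,7,3',4'-tetra-O-benzyl-4β-(2-ethoxyethoxy)epicatechin
Conditions: DDQ, 2-ethoxyethanol, CH2Cl2, rt
Reagents that add atoms: 2-ethoxyethanol, CCOCCO
Why: DDQ benzylic oxidation as in step 3; the C4 methylene of the lower unit is the only unhindered benzylic CH2 on an oxygenated ring A, the tertiary C4–H of the upper unit is shielded, and the alcohol should add anti to the axial 3-OH.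

Step 14
Reactants: 18 3,5,7,3',4'-penta-O-benzylepicatechin-(4β→8)-5,7,3',4'-tetra-O-benzyl-4β-(2-ethoxyethoxy)epicatechin; 15 3,5,7,3',4'-penta-O-benzylepicatechin-(4β→8)-5,7,3',4'-tetra-O-benzylcatechin (3 equiv, excess recovered)
Product: 19 octadeca-O-benzyl epicatechin-(4β→8)-epicatechin-(4β→8)-epicatechin-(4β→8)-catechin (3-OBn on units 1 and 3; free 3-OH on units 2 and 4)
Conditions: TMSOTf (cat.), CH2Cl2, −78 → −40 °C; aq. NaHCO3
Reagents that add atoms: none
Why: Lewis-acid Friedel–Crafts coupling; the C4 cation of unit 2 should be attacked by C8 of the upper ring A of 15 (the most accessible nucleophilic site, as in chain extension of benzylated procyanidins) anti to the axial 3-OH, setting C4 of unit 2 as 4β.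

Step 15
Reactants: 19 octadeca-O-benzyl epicatechin-(4β→8)-epicatechin-(4β→8)-epicatechin-(4β→8)-catechin
Product: 20 epicatechin-(4β→8)-epicatechin-(4β→8)-epicatechin-(4β→8)-catechin (the target arecatannin tetramer)
Conditions: H2 (1 atm), Pd(OH)2/C, THF/MeOH/H2O, rt
Reagents that add atoms: none
Why: hydrogenolysis of all eighteen benzyl ethers (sixteen phenolic, two aliphatic) under neutral conditions that touch no stereocentre and no interflavan bond.

**Compound list**

1 | (−)-epicatechin | Oc1cc(O)c2c(c1)O[C@H](c1ccc(O)c(O)c1)[C@H](O)C2 | starting material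
2 | 5,7,3',4'-tetra-O-benzyl-(−)-epicatechin | O(Cc1ccccc1)c1cc(OCc3ccccc3)c2c(c1)O[C@H](c1ccc(OCc3ccccc3)c(OCc3ccccc3)c1)[C@H](O)C2 | intermediate
3 | 3,5,7,3',4'-penta-O-benzyl-(−)-epicatechin | O(Cc1ccccc1)c1cc(OCc3ccccc3)c2c(c1)O[C@H](c1ccc(OCc3ccccc3)c(OCc3ccccc3)c1)[C@H](OCc1ccccc1)C2 | intermediate
4 | 3,5,7,3',4'-penta-O-benzyl-4β-(2-ethoxyethoxy)epicatechin | O(Cc1ccccc1)c1cc(OCc3ccccc3)c2c(c1)O[C@H](c1ccc(OCc3ccccc3)c(OCc3ccccc3)c1)[C@H](OCc1ccccc1)[C@H]2OCCOCC | intermediate
5 | 3,5-bis(benzyloxy)phenol | Oc1cc(OCc2ccccc2)cc(OCc2ccccc2)c1 | starting material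
6 | allyl 3,5-bis(benzyloxy)phenyl ether | C=CCOc1cc(OCc2ccccc2)cc(OCc2ccccc2)c1 | intermediate
7 | 2-allyl-3,5-bis(benzyloxy)phenol | Oc1cc(OCc2ccccc2)cc(OCc2ccccc2)c1CC=C | intermediate
8 | 4β-[3-allyl-4,6-bis(benzyloxy)-2-hydroxyphenyl]-3,5,7,3',4'-penta-O-benzylepicatechin | O(Cc1ccccc1)c1cc(OCc3ccccc3)c2c(c1)O[C@H](c1ccc(OCc3ccccc3)c(OCc3ccccc3)c1)[C@H](OCc1ccccc1)[C@H]2c1c(OCc2ccccc2)cc(OCc2ccccc2)c(CC=C)c1O | intermediate
9 | 3,4-bis(benzyloxy)benzoic acid | OC(=O)c1ccc(OCc2ccccc2)c(OCc2ccccc2)c1 | starting material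
10 | 3,4-bis(benzyloxy)benzoyl chloride | ClC(=O)c1ccc(OCc2ccccc2)c(OCc2ccccc2)c1 | intermediate
11 | 6-allyl-3,5-bis(benzyloxy)-2-(3,5,7,3',4'-penta-O-benzylepicatechin-4β-yl)phenyl 3,4-bis(benzyloxy)benzoate | O(Cc1ccccc1)c1cc(OCc3ccccc3)c2c(c1)O[C@H](c1ccc(OCc3ccccc3)c(OCc3ccccc3)c1)[C@H](OCc1ccccc1)[C@H]2c1c(OCc2ccccc2)cc(OCc2ccccc2)c(CC=C)c1OC(=O)c1ccc(OCc2ccccc2)c(OCc2ccccc2)c1 | intermediate
12 | 1-[3,4-bis(benzyloxy)phenyl]vinyl ether of phenol 8 (enol ether diene) | O(Cc1ccccc1)c1cc(OCc3ccccc3)c2c(c1)O[C@H](c1ccc(OCc3ccccc3)c(OCc3ccccc3)c1)[C@H](OCc1ccccc1)[C@H]2c1c(OCc2ccccc2)cc(OCc2ccccc2)c(CC=C)c1OC(=C)c1ccc(OCc2ccccc2)c(OCc2ccccc2)c1 | intermediate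
13 | 3,5,7,3',4'-penta-O-benzylepicatechin-(4β→8)-5,7,3',4'-tetra-O-benzylflav-2-ene | O(Cc1ccccc1)c1cc(OCc3ccccc3)c2c(c1)O[C@H](c1ccc(OCc3ccccc3)c(OCc3ccccc3)c1)[C@H](OCc1ccccc1)[C@H]2c1c(OCc2ccccc2)cc(OCc2ccccc2)c2c1OC(c1ccc(OCc3ccccc3)c(OCc3ccccc3)c1)=CC2 | intermediate
14 | C3 isopinocampheylborane adduct of 13 (2,3-trans) | O(Cc1ccccc1)c1cc(OCc3ccccc3)c2c(c1)O[C@H](c1ccc(OCc3ccccc3)c(OCc3ccccc3)c1)[C@H](OCc1ccccc1)[C@H]2c1c(OCc2ccccc2)cc(OCc2ccccc2)c2c1O[C@H](c1ccc(OCc3ccccc3)c(OCc3ccccc3)c1)[C@@H]([BH][C@H]1[C@H](C)[C@H]3C[C@@H](C1)C3(C)C)C2 | intermediate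
15 | 3,5,7,3',4'-penta-O-benzylepicatechin-(4β→8)-5,7,3',4'-tetra-O-benzylcatechin (lower unit 2R,3S, 3-OH free) | O(Cc1ccccc1)c1cc(OCc3ccccc3)c2c(c1)O[C@H](c1ccc(OCc3ccccc3)c(OCc3ccccc3)c1)[C@H](OCc1ccccc1)[C@H]2c1c(OCc2ccccc2)cc(OCc2ccccc2)c2c1O[C@H](c1ccc(OCc3ccccc3)c(OCc3ccccc3)c1)[C@@H](O)C2 | intermediate
16 | 3,5,7,3',4'-penta-O-benzylepicatechin-(4β→8)-(2R)-5,7,3',4'-tetra-O-benzylflavan-3-one | O(Cc1ccccc1)c1cc(OCc3ccccc3)c2c(c1)O[C@H](c1ccc(OCc3ccccc3)c(OCc3ccccc3)c1)[C@H](OCc1ccccc1)[C@H]2c1c(OCc2ccccc2)cc(OCc2ccccc2)c2c1O[C@H](c1ccc(OCc3ccccc3)c(OCc3ccccc3)c1)C(=O)C2 | intermediate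
17 | 3,5,7,3',4'-penta-O-benzylepicatechin-(4β→8)-5,7,3',4'-tetra-O-benzylepicatechin (lower unit 2R,3R, 3-OH free) | O(Cc1ccccc1)c1cc(OCc3ccccc3)c2c(c1)O[C@H](c1ccc(OCc3ccccc3)c(OCc3ccccc3)c1)[C@H](OCc1ccccc1)[C@H]2c1c(OCc2ccccc2)cc(OCc2ccccc2)c2c1O[C@H](c1ccc(OCc3ccccc3)c(OCc3ccccc3)c1)[C@H](O)C2 | intermediate
18 | 3,5,7,3',4'-penta-O-benzylepicatechin-(4β→8)-5,7,3',4'-tetra-O-benzyl-4β-(2-ethoxyethoxy)epicatechin | O(Cc1ccccc1)c1cc(OCc3ccccc3)c2c(c1)O[C@H](c1ccc(OCc3ccccc3)c(OCc3ccccc3)c1)[C@H](OCc1ccccc1)[C@H]2c1c(OCc2ccccc2)cc(OCc2ccccc2)c2c1O[C@H](c1ccc(OCc3ccccc3)c(OCc3ccccc3)c1)[C@H](O)[C@H]2OCCOCC | intermediate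
19 | octadeca-O-benzyl epicatechin-(4β→8)-epicatechin-(4β→8)-epicatechin-(4β→8)-catechin (3-OBn on units 1 and 3; 3-OH free on units 2 and 4) | O(Cc1ccccc1)c1cc(OCc3ccccc3)c2c(c1)O[C@H](c1ccc(OCc3ccccc3)c(OCc3ccccc3)c1)[C@H](OCc1ccccc1)[C@H]2c1c(OCc2ccccc2)cc(OCc2ccccc2)c2c1O[C@H](c1ccc(OCc3ccccc3)c(OCc3ccccc3)c1)[C@H](O)[C@H]2c1c(OCc2ccccc2)cc(OCc2ccccc2)c2c1O[C@H](c1ccc(OCc3ccccc3)c(OCc3ccccc3)c1)[C@H](OCc1ccccc1)[C@H]2c1c(OCc2ccccc2)cc(OCc2ccccc2)c2c1O[C@H](c1ccc(OCc3ccccc3)c(OCc3ccccc3)c1)[C@@H](O)C2 | intermediate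
20 | epicatechin-(4β→8)-epicatechin-(4β→8)-epicatechin-(4β→8)-catechin (the arecatannin tetramer) | Oc1cc(O)c2c(c1)O[C@H](c1ccc(O)c(O)c1)[C@H](O)[C@H]2c1c(O)cc(O)c2c1O[C@H](c1ccc(O)c(O)c1)[C@H](O)[C@H]2c1c(O)cc(O)c2c1O[C@H](c1ccc(O)c(O)c1)[C@H](O)[C@H]2c1c(O)cc(O)c2c1O[C@H](c1ccc(O)c(O)c1)[C@@H](O)C2 | target

**Step count and risks**

Total steps: 15. Longest linear sequence: 12 (steps 1, 2, 3, 6, 8, 9, 10, 11, 12, 13, 14, 15); steps 4 and 5 and step 7 are side branches.

Step 9 (key step). The risk is that the titanium alkylidene fails to engage the crowded diene, so that the reaction stalls at the enol ether and this hydrolyses on work-up. The fallback forms the same C2=C3 bond by reductive carbonyl coupling instead of metathesis. It sets out from 11: Lemieux–Johnson cleavage of the allyl group (OsO4 cat., NaIO4, 2,6-lutidine, dioxane/H2O) should give the arylacetaldehyde ester F1, and an intramolecular McMurry-type oxo-ester coupling with low-valent titanium (TiCl3, Zn, DME, reflux) should close the enol ether ring. It returns to the route at 13.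

Step 10. The risk is poor facial discrimination by the terpenyl borane on the hindered enol ether beside the chiral upper unit. The fallback replaces reagent control by a dynamic kinetic resolution and sets out from 13. Hydroboration–oxidation with BH3·SMe2 should give 15 together with its (2S,3R) lower-unit diastereomer F2; pure 15 needed as the nucleophile of step 14 is separated by chromatography. The remaining mixture is oxidised with Dess–Martin periodinane to 16 and its C2-epimeric ketone F3, which interconvert through the enol. Noyori-type transfer hydrogenation with RuCl(p-cymene)(TsDPEN), HCO2H/Et3N (ligand enantiomer fixed on the monomeric model ketone) should funnel both epimers to the 2,3-cis alcohol. It returns to the route at 17.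

Step 13. The risk is competing hydride abstraction at the doubly benzylic C4–H of the upper unit, leading to cleavage or over-oxidation of the dimer. The fallback changes the order of assembly to chain extension, so that C4 is only ever activated on monomers; unit 2 then comes from step 1 material, while ring C of unit 4 still comes from step 9. It sets out from 2: DDQ/2-ethoxyethanol should give 5,7,3',4'-tetra-O-benzyl-4β-(2-ethoxyethoxy)epicatechin F4. Coupling of F4 with excess 15 (TMSOTf, CH2Cl2, −78 °C) should give the protected trimer F5 (units 2 to 4), and coupling of F5 with 4 under the same conditions should add unit 1 at C8 of unit 2. It returns to the route at 19.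

Further compounds
F1 | step 9 | 3,5-bis(benzyloxy)-6-(2-oxoethyl)-2-(3,5,7,3',4'-penta-O-benzylepicatechin-4β-yl)phenyl 3,4-bis(benzyloxy)benzoate | O(Cc1ccccc1)c1cc(OCc3ccccc3)c2c(c1)O[C@H](c1ccc(OCc3ccccc3)c(OCc3ccccc3)c1)[C@H](OCc1ccccc1)[C@H]2c1c(OCc2ccccc2)cc(OCc2ccccc2)c(CC=O)c1OC(=O)c1ccc(OCc2ccccc2)c(OCc2ccccc2)c1
F2 | step 10 | 3,5,7,3',4'-penta-O-benzylepicatechin-(4β→8)-(2S,3R)-5,7,3',4'-tetra-O-benzyl-2,3-trans-flavan-3-ol | O(Cc1ccccc1)c1cc(OCc3ccccc3)c2c(c1)O[C@H](c1ccc(OCc3ccccc3)c(OCc3ccccc3)c1)[C@H](OCc1ccccc1)[C@H]2c1c(OCc2ccccc2)cc(OCc2ccccc2)c2c1O[C@@H](c1ccc(OCc3ccccc3)c(OCc3ccccc3)c1)[C@H](O)C2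
F3 | step 10 | 3,5,7,3',4'-penta-O-benzylepicatechin-(4β→8)-(2S)-5,7,3',4'-tetra-O-benzylflavan-3-one | O(Cc1ccccc1)c1cc(OCc3ccccc3)c2c(c1)O[C@H](c1ccc(OCc3ccccc3)c(OCc3ccccc3)c1)[C@H](OCc1ccccc1)[C@H]2c1c(OCc2ccccc2)cc(OCc2ccccc2)c2c1O[C@@H](c1ccc(OCc3ccccc3)c(OCc3ccccc3)c1)C(=O)C2
F4 | step 13 | 5,7,3',4'-tetra-O-benzyl-4β-(2-ethoxyethoxy)epicatechin | O(Cc1ccccc1)c1cc(OCc3ccccc3)c2c(c1)O[C@H](c1ccc(OCc3ccccc3)c(OCc3ccccc3)c1)[C@H](O)[C@H]2OCCOCC
F5 | step 13 | 5,7,3',4'-tetra-O-benzylepicatechin-(4β→8)-3,5,7,3',4'-penta-O-benzylepicatechin-(4β→8)-5,7,3',4'-tetra-O-benzylcatechin | O(Cc1ccccc1)c1cc(OCc3ccccc3)c2c(c1)O[C@H](c1ccc(OCc3ccccc3)c(OCc3ccccc3)c1)[C@H](O)[C@H]2c1c(OCc2ccccc2)cc(OCc2ccccc2)c2c1O[C@H](c1ccc(OCc3ccccc3)c(OCc3ccccc3)c1)[C@H](OCc1ccccc1)[C@H]2c1c(OCc2ccccc2)cc(OCc2ccccc2)c2c1O[C@H](c1ccc(OCc3ccccc3)c(OCc3ccccc3)c1)[C@@H](O)C2
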